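## Retrosynthetic overview

- The target butyrolactone is opened at its ester C–O bond to a γ-hydroxy acid. This comes from reducing the C=O of an isomeric lactone, a 2-aryl-4-benzyl-5-oxooxolane-3-carboxylic acid, whose ring oxygen already sits on the future carbinol carbon with the correct configuration.
- That lactone acid, resolved as an amine salt, comes from the C2-symmetric dehydrodiferulic acid dilactone by hydrogenolysis of one benzylic C–O bond.
- The dilactone comes from two molecules of ferulic acid by phenol oxidation: 8–8' radical coupling, then double lactonisation of the bis-quinone methide.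
- Ring order: both lactone rings of the bicycle form together first; one is cut reductively; the other is cut at its C=O and the target lactone ring closes last.

Locants used below: C7/C7' are the benzylic carbons, C8/C8' the two carbons joined in the coupling, and C9/C9' the carboxyl carbons of the two ferulic acid units. In the target, C9 is the lactone C=O, C9' the OCH2, C7 the carbinol carbon and C7' the benzylic CH2.

Assumption: which antipode of 1-phenylethylamine gives the less soluble salt with the (2S,3S,4R)-acid cannot be predicted. The pairing is assigned by a test crystallisation. Racemic compounds before the resolution are drawn as the enantiomer that is carried forward.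

## Route

Step 1
Reactants: 1 ferulic acid, (E)-3-(4-hydroxy-3-methoxyphenyl)prop-2-enoic acid (2 molecules)
Product: 3 rac-(3S*,3aS*,6S*,6aS*)-3,6-bis(4-hydroxy-3-methoxyphenyl)tetrahydro-1H,3H-furo[3,4-c]furan-1,4-dione (dilactone; cis-fused; both aryl groups exo), via bis-quinone methide diacid 2 (not isolated)
Conditions: FeCl3·6H2O (2.2 equiv), H2O/acetone 4:1, N2, rt, 12 h; crystallise
Reagents that add atoms: none
Why: Oxidative phenol coupling: FeCl3 (trivalent iron, a one-electron oxidant) gives the ferulate phenoxyl radical, two radicals join C8–C8', and each CO2H then adds 5-exo to the quinone methide of the other half; only the like (2R*,3R*) bis-quinone methide can close twice to the cis-fused bicycle and each aryl group ends on the convex face, so all four stereocentres are fixed relative to one another (racemate).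

Step 2
Reactants: 3 rac-dilactone
Product: 4 rac-(2S*,3S*,4R*)-2-(4-hydroxy-3-methoxyphenyl)-4-[(4-hydroxy-3-methoxyphenyl)methyl]-5-oxooxolane-3-carboxylic acid
Conditions: H2 (1–3 atm, stopped at 1.0 equiv uptake), 10% Pd/C, THF/AcOH 20:1, rt; SiO2 (recovered 3 recycled)
Reagents that add atoms: none
Why: Hydrogenolysis of a benzylic C–O(acyl) bond on palladium: one of the two equivalent ArCH–O bonds is cut to ArCH2 plus CO2H, the strained bicycle reacting faster than the monocyclic product so the reaction can be stopped after one equivalent of H2; no stereocentre is touched, which leaves aryl/CO2H trans and CO2H/benzyl cis.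

Step 3
Reactants: 4 rac-lactone acid
Product: 5 1-phenylethylammonium (2S,3S,4R)-2-(4-hydroxy-3-methoxyphenyl)-4-[(4-hydroxy-3-methoxyphenyl)methyl]-5-oxooxolane-3-carboxylate
Conditions: 1-phenylethylamine (0.5 equiv; enantiomer chosen by trial to crystallise with the (2S,3S,4R)-acid), EtOH/EtOAc, 40 °C → 4 °C; recrystallise to constant rotation (er checked by chiral HPLC of a liberated sample)
Reagents that add atoms: 1-phenylethylamine, CC(N)c1ccccc1
Why: Classical resolution through diastereomeric salts (half-equivalent method): only the CO2H of 4 is acidic enough to protonate the amine, the less soluble salt is crystallised and the antipode stays in the liquor as free acid; no stereocentre is made or broken.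

Step 4
Reactants: 5 1-phenylethylammonium salt of the (2S,3S,4R)-lactone acid
Product: 9 (3S,4R)-3-[(S)-hydroxy(4-hydroxy-3-methoxyphenyl)methyl]-4-[(4-hydroxy-3-methoxyphenyl)methyl]oxolan-2-one (target), via free lactone acid 6 (not isolated), via lactol 7 (not isolated), via dihydroxy acid 8 (not isolated)
Conditions: 1 M HCl/EtOAc partition, 0 °C; i-Bu2AlH (5.5 equiv), THF, −78 °C, 2 h; EtOH then NaBH4 (4 equiv), −40 → 0 °C; 1 M HCl to pH 2, 0 °C, EtOAc extraction; PPTS (cat.), EtOAc, rt
Reagents that add atoms: none
Why: Chemoselective hydride reduction followed by lactonisation: at −78 °C i-Bu2AlH converts CO2H and both ArOH into inert aluminium carboxylate and phenoxides and reduces only the lactone to the lactol, NaBH4 reduces the ring-opened hydroxy aldehyde to CH2OH, and on acidification the CO2H closes onto this new primary OH (γ-lactone; the benzylic OH could only give a β-lactone); the benzylic C7–O bond, C8 and C8' are never broken, so the three stereocentres of 5 become the (S)-carbinol, C3 (S) and C4 (R) of the target.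

## Compound list

1 | ferulic acid, (E)-3-(4-hydroxy-3-methoxyphenyl)prop-2-enoic acid | COc1cc(/C=C/C(=O)O)ccc1O | starting material
2 | rac-(2R*,3R*)-2,3-bis[(3-methoxy-4-oxocyclohexa-2,5-dien-1-ylidene)methyl]butanedioic acid (8–8' bis-quinone methide; not isolated) | COC1=CC(=C[C@@H](C(=O)O)[C@H](C(=O)O)C=C2C=CC(=O)C(OC)=C2)C=CC1=O | intermediate
3 | rac-(3S*,3aS*,6S*,6aS*)-3,6-bis(4-hydroxy-3-methoxyphenyl)tetrahydro-1H,3H-furo[3,4-c]furan-1,4-dione (racemate) | O=C1O[C@H](c3ccc(O)c(OC)c3)[C@H]2C(=O)O[C@H](c3ccc(O)c(OC)c3)[C@@H]12 | intermediate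
4 | rac-(2S*,3S*,4R*)-2-(4-hydroxy-3-methoxyphenyl)-4-[(4-hydroxy-3-methoxyphenyl)methyl]-5-oxooxolane-3-carboxylic acid (racemate) | O=C1O[C@H](c2ccc(O)c(OC)c2)[C@@H](C(=O)O)[C@H]1Cc1ccc(O)c(OC)c1 | intermediate
5 | 1-phenylethylammonium (2S,3S,4R)-2-(4-hydroxy-3-methoxyphenyl)-4-[(4-hydroxy-3-methoxyphenyl)methyl]-5-oxooxolane-3-carboxylate (single amine enantiomer; its stereocentre left unspecified in the SMILES here and in step 3) | O=C1O[C@H](c2ccc(O)c(OC)c2)[C@@H](C(=O)[O-])[C@H]1Cc1ccc(O)c(OC)c1.CC([NH3+])c1ccccc1 | intermediate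
6 | (2S,3S,4R)-2-(4-hydroxy-3-methoxyphenyl)-4-[(4-hydroxy-3-methoxyphenyl)methyl]-5-oxooxolane-3-carboxylic acid (single enantiomer; not isolated) | O=C1O[C@H](c2ccc(O)c(OC)c2)[C@@H](C(=O)O)[C@H]1Cc1ccc(O)c(OC)c1 | intermediate
7 | (2S,3S,4R)-5-hydroxy-2-(4-hydroxy-3-methoxyphenyl)-4-[(4-hydroxy-3-methoxyphenyl)methyl]oxolane-3-carboxylic acid (lactol; anomeric mixture; not isolated) | OC1O[C@H](c2ccc(O)c(OC)c2)[C@@H](C(=O)O)[C@H]1Cc1ccc(O)c(OC)c1 | intermediate
8 | (2S,3R)-4-hydroxy-2-[(S)-hydroxy(4-hydroxy-3-methoxyphenyl)methyl]-3-[(4-hydroxy-3-methoxyphenyl)methyl]butanoic acid (not isolated) | O[C@H](c1ccc(O)c(OC)c1)[C@@H](C(=O)O)[C@H](CO)Cc1ccc(O)c(OC)c1 | intermediate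
9 | (3S,4R)-3-[(S)-hydroxy(4-hydroxy-3-methoxyphenyl)methyl]-4-[(4-hydroxy-3-methoxyphenyl)methyl]oxolan-2-one | COc1cc(C[C@H]2COC(=O)[C@@H]2[C@H](O)c2ccc(O)c(OC)c2)ccc1O | target

## Step count and risks

Total step count: 4. Longest linear sequence: 4 (one linear sequence from 1). Step 1 is expected to be low-yielding (about 20–30%, with 8–5 and 8–O–4 dimers as by-products), but it is a long-known reaction type run on a very cheap acid, so it is a yield risk and not a feasibility risk. The three steps most likely to fail are steps 2, 3 and 4.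

Step 2 (stopping at the mono-acid; risk of over-reduction to the dibenzylsuccinic acid or of sluggish C–O cleavage). The fallback sets out from 3 and opens one lactone with base instead of hydrogen. NaHCO3 in aqueous acetone at rt lets one phenoxide expel its benzylic carboxylate (E1cB), and the quinone methide tautomerises through the C–H next to the surviving lactone C=O. This gives the arylidene lactone acid rac-(2S*,3S*)-2-(4-hydroxy-3-methoxyphenyl)-4-[(E)-(4-hydroxy-3-methoxyphenyl)methylidene]-5-oxooxolane-3-carboxylic acid F1. The second lactone is no longer part of a strained bicycle and should open much more slowly. The C=C alone is then hydrogenated (H2 1 atm, 5% Pd/C, neutral EtOAc, stopped at 1 equiv; C=C saturation is much faster than benzylic C–O cleavage without acid). Hydrogen is delivered to the face opposite the neighbouring CO2H, which puts the benzyl group cis to CO2H, and the route is rejoined at 4.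

Step 3 (no selective crystallisation, or amine-induced opening of the base-labile p-hydroxybenzylic lactone). The fallback resolves the neutral bicycle one step earlier by chromatography. Setting out from 3, preparative chiral SFC (amylose tris(3,5-dimethylphenylcarbamate) phase, CO2/MeOH) gives (3S,3aS,6S,6aS)-3,6-bis(4-hydroxy-3-methoxyphenyl)tetrahydro-1H,3H-furo[3,4-c]furan-1,4-dione F2. Its configuration is assigned by ECD or X-ray, or by taking a sample through to 9. Hydrogenolysis under the conditions of step 2 then gives the free acid directly, and the route is rejoined at 6.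

Step 4 (risks: loss of the benzylic lactone oxygen through a phenoxide-driven quinone methide, partial reduction of the carboxylate, epimerisation at C8' at the aldehyde stage, acid-induced cyclisation of the benzylic alcohol). The fallback protects the phenols first and then uses carboxylate/borohydride selectivity. Setting out from 6, TBSCl/imidazole/DMF gives the tris-silyl compound tert-butyldimethylsilyl (2S,3S,4R)-2-[4-(tert-butyldimethylsilyloxy)-3-methoxyphenyl]-4-{[4-(tert-butyldimethylsilyloxy)-3-methoxyphenyl]methyl}-5-oxooxolane-3-carboxylate F3. AcOH/THF/H2O cleaves only the silyl ester, giving the bis-silyl ether acid (2S,3S,4R)-2-[4-(tert-butyldimethylsilyloxy)-3-methoxyphenyl]-4-{[4-(tert-butyldimethylsilyloxy)-3-methoxyphenyl]methyl}-5-oxooxolane-3-carboxylic acid F4. LiBH4 (THF, 0 °C → rt) reduces the lactone but not the lithium carboxylate, and with no free phenoxide the benzylic C–O bond cannot be expelled. This gives the bis-silyl dihydroxy acid (2S,3R)-4-hydroxy-2-{(S)-hydroxy[4-(tert-butyldimethylsilyloxy)-3-methoxyphenyl]methyl}-3-{[4-(tert-butyldimethylsilyloxy)-3-methoxyphenyl]methyl}butanoic acid F5. On acidification it lactonises to the bis-silyl ether of the target, (3S,4R)-3-{(S)-hydroxy[4-(tert-butyldimethylsilyloxy)-3-methoxyphenyl]methyl}-4-{[4-(tert-butyldimethylsilyloxy)-3-methoxyphenyl]methyl}oxolan-2-one F6. TBAF buffered with AcOH (THF, 0 °C) removes both silyl groups, and the route is rejoined at 9.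

## Further compounds

F1 | step 2 | rac-(2S*,3S*)-2-(4-hydroxy-3-methoxyphenyl)-4-[(E)-(4-hydroxy-3-methoxyphenyl)methylidene]-5-oxooxolane-3-carboxylic acid | COc1cc(/C=C2/C(=O)O[C@H](c3ccc(O)c(OC)c3)[C@H]2C(=O)O)ccc1O
F2 | step 3 | (3S,3aS,6S,6aS)-3,6-bis(4-hydroxy-3-methoxyphenyl)tetrahydro-1H,3H-furo[3,4-c]furan-1,4-dione | O=C1O[C@H](c3ccc(O)c(OC)c3)[C@H]2C(=O)O[C@H](c3ccc(O)c(OC)c3)[C@@H]12
F3 | step 4 | tert-butyldimethylsilyl (2S,3S,4R)-2-[4-(tert-butyldimethylsilyloxy)-3-methoxyphenyl]-4-{[4-(tert-butyldimethylsilyloxy)-3-methoxyphenyl]methyl}-5-oxooxolane-3-carboxylate | O=C1O[C@H](c2ccc(O[Si](C)(C)C(C)(C)C)c(OC)c2)[C@@H](C(=O)O[Si](C)(C)C(C)(C)C)[C@H]1Cc1ccc(O[Si](C)(C)C(C)(C)C)c(OC)c1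
F4 | step 4 | (2S,3S,4R)-2-[4-(tert-butyldimethylsilyloxy)-3-methoxyphenyl]-4-{[4-(tert-butyldimethylsilyloxy)-3-methoxyphenyl]methyl}-5-oxooxolane-3-carboxylic acid | O=C1O[C@H](c2ccc(O[Si](C)(C)C(C)(C)C)c(OC)c2)[C@@H](C(=O)O)[C@H]1Cc1ccc(O[Si](C)(C)C(C)(C)C)c(OC)c1
F5 | step 4 | (2S,3R)-4-hydroxy-2-{(S)-hydroxy[4-(tert-butyldimethylsilyloxy)-3-methoxyphenyl]methyl}-3-{[4-(tert-butyldimethylsilyloxy)-3-methoxyphenyl]methyl}butanoic acid | O[C@H](c1ccc(O[Si](C)(C)C(C)(C)C)c(OC)c1)[C@@H](C(=O)O)[C@H](CO)Cc1ccc(O[Si](C)(C)C(C)(C)C)c(OC)c1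
F6 | step 4 | (3S,4R)-3-{(S)-hydroxy[4-(tert-butyldimethylsilyloxy)-3-methoxyphenyl]methyl}-4-{[4-(tert-butyldimethylsilyloxy)-3-methoxyphenyl]methyl}oxolan-2-one | COc1cc(C[C@H]2COC(=O)[C@@H]2[C@H](O)c2ccc(O[Si](C)(C)C(C)(C)C)c(OC)c2)ccc1O[Si](C)(C)C(C)(C)C
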